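**Retrosynthetic overview** (germacrane numbering: C1–C10 carbocycle, C12 lactone carbonyl on O–C6, C11=C13 methylene, C14 formyl carbon, C15 oxirane CH2)

1. Late stage: C14 aldehyde from allylic oxidation of a C10 methyl; C8 ester by Mitsunobu inversion; C9=C10 by ring-closing metathesis (the ten-membered carbocycle is an eight-membered oxacycle across the cis-oxane, so the alkene can only be ring-cis).
2. C7–C8 and the C11=C13 methylene by Barbier allylation of acrolein with an α-(bromomethyl)butenolide.
3. Key disconnection: C5–C6 and O–C1 in one flask, by chelation-controlled vinylogous Mukaiyama aldol of 2-silyloxyfuran 13 with α-oxiranyl aldehyde 8, then 6-exo palladium allylic etherification. Enabling feature: the carbinol carbon C5 lies between the lactone γ-carbon C6 (a furanone γ-position) and the oxirane carbon C4 (a chelating α-oxygen), and its oxygen is five atoms from C1, which is allylic to C10; the C5 oxygen therefore closes the oxane ring (O, C1, C2, C3, C4, C5) on a 2-methylallyl palladium unit.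
4. Stereochemistry: C4 is set by amine-catalysed epoxidation; C5, C6 and C1 are relayed from it in the key step; C7 and C8 follow from C6.
5. Ring order: oxirane, then butenolide and oxane together (key step), then α-methylene lactone, then carbocycle.

Key step: step 8

Assumption: in step 5 the (R)-configured diarylprolinol silyl ether is taken to give the 2R oxirane; if the sense of induction is opposite, its antipode is used.
Assumption: the indium allylation of step 11 is taken to follow the closed chair transition state and to give the 7,8-anti (8S) carbinol, which is why step 13 inverts C8.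

Step 1
Reactants: 1 cyclopentene
Product: 2 5,5-dimethoxypentanal
Conditions: O3, CH2Cl2/MeOH, −78 °C; p-TsOH (cat.), 23 °C; NaHCO3; Me2S
Reagents that add atoms: ozone, [O-][O+]=O; methanol, CO
Why: Ozonolysis in methanol with acid-catalysed acetalisation of one terminus and reductive work-up of the other differentiates the two ends of the C1–C5 chain.

Step 2
Reactants: 2 5,5-dimethoxypentanal; 3 prop-1-en-2-ylmagnesium bromide
Product: 5 7,7-dimethoxy-2-methylhept-1-en-3-yl methyl carbonate (racemic), via bromomagnesium alkoxide 4 (not isolated)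
Conditions: THF, −78 to 0 °C; then ClCO2Me, 0 to 23 °C
Reagents that add atoms: methyl chloroformate, COC(=O)Cl
Why: Grignard 1,2-addition to the free aldehyde (future C1) and acylation of the magnesium alkoxide give the 2-methylallyl carbonate; the new centre is left racemic because it is erased in the allylpalladium intermediate of step 8.

Step 3
Reactants: 5 7,7-dimethoxy-2-methylhept-1-en-3-yl methyl carbonate
Product: 6 methyl 2-methyl-7-oxohept-1-en-3-yl carbonate
Conditions: p-TsOH·H2O (cat.), acetone/H2O, 23 °C
Reagents that add atoms: water, O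
Why: Mild acid hydrolysis of the dimethyl acetal frees the C5 aldehyde while the allylic carbonate survives.

Step 4
Reactants: 6 methyl 2-methyl-7-oxohept-1-en-3-yl carbonate
Product: 7 methyl 2-methyl-6-methylidene-7-oxohept-1-en-3-yl carbonate
Conditions: 37% aq. CH2O, pyrrolidine (10 mol%), propionic acid (10 mol%), i-PrOH, 45 °C
Reagents that add atoms: formaldehyde, C=O
Why: Amine/acid-catalysed Mannich condensation and elimination (organocatalytic α-methylenation of an aldehyde) brings in C15 as the methylidene group on C4.

Step 5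
Reactants: 7 methyl 2-methyl-6-methylidene-7-oxohept-1-en-3-yl carbonate
Product: 8 methyl 1-[(2R)-2-formyloxiran-2-yl]-4-methylpent-4-en-3-yl carbonate (both epimers at the carbonate carbon)
Conditions: 35% aq. H2O2, (R)-2-[diphenyl(trimethylsilyloxy)methyl]pyrrolidine (10 mol%), CH2Cl2, 23 °C
Reagents that add atoms: hydrogen peroxide, OO
Why: Iminium/enamine-catalysed nucleophilic epoxidation of the α-substituted acrolein should set C4, the only catalyst-controlled stereocentre, through face shielding of the enamine that closes the oxirane; the electron-neutral isopropenyl group does not react with H2O2.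

Step 6
Reactants: 9 furan-3-ylmethanol
Product: 12 3-(hydroxymethyl)furan-2(5H)-one, via dilithiated furanmethanol 10 (not isolated), via lithium furyltrimethoxyborate 11 (not isolated)
Conditions: n-BuLi (2.2 equiv), THF, −78 to 0 °C; B(OMe)3, −78 °C; AcOH, 30% aq. H2O2, 0 to 23 °C
Reagents that add atoms: hydrogen peroxide, OO
Why: The lithium alkoxide directs the second lithiation to C2 of the furan (directed ortho-metalation), and oxidation of the derived borate gives the 2-hydroxyfuran, which tautomerises to the butenolide.

Step 7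
Reactants: 12 3-(hydroxymethyl)furan-2(5H)-one
Product: 13 tert-butyl{[2-(tert-butyldimethylsilyloxy)furan-3-yl]methoxy}dimethylsilane
Conditions: TBSOTf (2.2 equiv), Et3N, CH2Cl2, 0 °C
Reagents that add atoms: tert-butyldimethylsilyl trifluoromethanesulfonate, CC(C)(C)[Si](C)(C)OS(=O)(=O)C(F)(F)F
Why: Silyl triflate and amine silylate the primary alcohol and convert the butenolide by soft enolisation into the aromatic 2-silyloxyfuran, a vinylogous silyl ketene acetal.

Step 8
Reactants: 8 methyl 1-[(2R)-2-formyloxiran-2-yl]-4-methylpent-4-en-3-yl carbonate; 13 tert-butyl{[2-(tert-butyldimethylsilyloxy)furan-3-yl]methoxy}dimethylsilane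
Product: 15 (5S)-3-[(tert-butyldimethylsilyloxy)methyl]-5-[(3R,4R,6R)-6-(prop-1-en-2-yl)-1,5-dioxaspiro[2.5]octan-4-yl]furan-2(5H)-one, via aldol adduct 14 (not isolated)
Conditions: 13 (1.3 equiv), MgBr2·OEt2 (2.5 equiv), CH2Cl2, −78 °C; pH 7 buffer, Et3N; then THF, Pd(PPh3)4 (5 mol%), 23 °C, same flask
Reagents that add atoms: none
Why: MgBr2 binds the aldehyde oxygen and the oxirane oxygen of 8 as a five-membered chelate and the silyloxyfuran adds through its 5-position (future C6) in an open transition state to give 14 (vinylogous Mukaiyama aldol; closest known type: chelation-controlled Lewis-acid additions of 2-silyloxyfurans to α-oxygenated aldehydes), after which zerovalent palladium ionises the allylic carbonate and the C5 hydroxyl attacks C1 (Tsuji–Trost allylic etherification). The only ring closed is the oxane (O, C1–C5), by 6-exo attack of oxygen on the substituted terminus of the 2-methylallyl palladium unit; the butenolide ring arrives intact with the furan. C5: with C=O held syn to the oxirane oxygen, the furan should attack the carbonyl face flanked by that oxygen and anti to the oxirane CH2, which gives the 4,5-relationship of the target, whereas non-chelated, dipole-minimised attack would give the C5 epimer. C6: the open antiperiplanar transition state typical of Lewis-acid silyloxyfuran additions should give the threo (5,6-syn) carbinol. C1: the two faces of the allyl unit interconvert through its CH2 terminus, so both carbonate epimers converge, and the chair-like transition state with the C1 and C5 substituents equatorial gives the 2,6-cis oxane. The step needs γ- over α-attack of the furan (normal for 3-substituted 2-silyloxyfurans), chelation over dipole control (bidentate Lewis acid, non-coordinating solvent, −78 °C) and six- over eight-membered etherification (ring size); the silyl ether and the isopropenyl group are inert, and the oxirane is protected from bromide by the low temperature and by buffering before warming.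

Step 9
Reactants: 15 (5S)-3-[(tert-butyldimethylsilyloxy)methyl]-5-[(3R,4R,6R)-6-(prop-1-en-2-yl)-1,5-dioxaspiro[2.5]octan-4-yl]furan-2(5H)-one
Product: 16 (5S)-3-(hydroxymethyl)-5-[(3R,4R,6R)-6-(prop-1-en-2-yl)-1,5-dioxaspiro[2.5]octan-4-yl]furan-2(5H)-one
Conditions: HF·pyridine, pyridine, THF, 0 °C
Reagents that add atoms: none
Why: Buffered fluoride cleavage of the primary silyl ether should leave the oxirane, the allylic ether and the butenolide untouched.

Step 10
Reactants: 16 (5S)-3-(hydroxymethyl)-5-[(3R,4R,6R)-6-(prop-1-en-2-yl)-1,5-dioxaspiro[2.5]octan-4-yl]furan-2(5H)-one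
Product: 17 (5S)-3-(bromomethyl)-5-[(3R,4R,6R)-6-(prop-1-en-2-yl)-1,5-dioxaspiro[2.5]octan-4-yl]furan-2(5H)-one
Conditions: CBr4, PPh3, CH2Cl2, 0 °C
Reagents that add atoms: carbon tetrabromide, BrC(Br)(Br)Br
Why: Appel bromination converts the allylic alcohol into the α-(bromomethyl)butenolide under neutral conditions.

Step 11
Reactants: 17 (5S)-3-(bromomethyl)-5-[(3R,4R,6R)-6-(prop-1-en-2-yl)-1,5-dioxaspiro[2.5]octan-4-yl]furan-2(5H)-one; 18 acrolein
Product: 19 (4R,5S)-4-[(1S)-1-hydroxyprop-2-en-1-yl]-3-methylidene-5-[(3R,4R,6R)-6-(prop-1-en-2-yl)-1,5-dioxaspiro[2.5]octan-4-yl]dihydrofuran-2(3H)-one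
Conditions: In powder, THF/H2O, 23 °C
Reagents that add atoms: none
Why: Barbier allylation: the allylindium from 17 adds through its γ-carbon C7 to the aldehyde in a 1,2 sense and the allylic shift creates the C11=C13 methylene; C7 is set anti to the oxanyl group on C6 (trans lactone), and C8 by the chair transition state in which the ring-locked C6 substituent is equatorial (7,8-anti, 8S).

Step 12
Reactants: 19 (4R,5S)-4-[(1S)-1-hydroxyprop-2-en-1-yl]-3-methylidene-5-[(3R,4R,6R)-6-(prop-1-en-2-yl)-1,5-dioxaspiro[2.5]octan-4-yl]dihydrofuran-2(3H)-one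
Product: 20 (1R,4R,5R,6S,7R,8S,9Z)-1,5:4,15-diepoxy-8-hydroxygermacra-9,11(13)-dien-12,6-olide
Conditions: second-generation Hoveyda–Grubbs catalyst (10 mol%), toluene (1 mM), 80 °C
Reagents that add atoms: none
Why: Ring-closing metathesis: ruthenium loads on the monosubstituted C9 vinyl group and closes onto the isopropenyl group; inside the eight-membered oxacycle the new trisubstituted alkene can only have C1 and C8 cis, which is the geometry of the target.

Step 13
Reactants: 20 (1R,4R,5R,6S,7R,8S,9Z)-1,5:4,15-diepoxy-8-hydroxygermacra-9,11(13)-dien-12,6-olide; 21 methacrylic acid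
Product: 22 (1R,4R,5R,6S,7R,8R,9Z)-1,5:4,15-diepoxy-8-(methacryloyloxy)germacra-9,11(13)-dien-12,6-olide
Conditions: PPh3, DIAD, THF, 0 to 23 °C
Reagents that add atoms: none
Why: Mitsunobu esterification displaces the activated C8 oxygen by the carboxylate with SN2 inversion, turning the 8S alcohol into the 8R ester; the ester is introduced only after metathesis because an allylic methacrylate would close to a butenolide.

Step 14
Reactants: 22 (1R,4R,5R,6S,7R,8R,9Z)-1,5:4,15-diepoxy-8-(methacryloyloxy)germacra-9,11(13)-dien-12,6-olide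
Product: 23 (1R,4R,5R,6S,7R,8R,9Z)-1,5:4,15-diepoxy-14-hydroxy-8-(methacryloyloxy)germacra-9,11(13)-dien-12,6-olide
Conditions: SeO2 (0.5 equiv), t-BuOOH, CH2Cl2, 23 °C
Reagents that add atoms: tert-butyl hydroperoxide, CC(C)(C)OO
Why: SeO2 allylic oxidation (ene reaction, then [2,3]-sigmatropic shift) should take the C10 methyl, which is trans to C8 and the only allylic C–H on an electron-rich alkene that does not lead to a bridgehead alkene; C14 hydroxylation of germacranolides carrying an oxirane and an α-methylene lactone is a close analogy.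

Step 15
Reactants: 23 (1R,4R,5R,6S,7R,8R,9Z)-1,5:4,15-diepoxy-14-hydroxy-8-(methacryloyloxy)germacra-9,11(13)-dien-12,6-olide
Product: 24 (1R,4R,5R,6S,7R,8R,9E)-1,5:4,15-diepoxy-8-(methacryloyloxy)-14-oxogermacra-9,11(13)-dien-12,6-olide
Conditions: MnO2, CH2Cl2, 23 °C
Reagents that add atoms: none
Why: MnO2 oxidises only the primary allylic alcohol, giving the conjugated aldehyde without touching the oxirane, the esters or the alkene geometry.

**Compound list**

1 | cyclopentene | C1=CCCC1 | starting material
2 | 5,5-dimethoxypentanal | COC(OC)CCCC=O | intermediate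
3 | prop-1-en-2-ylmagnesium bromide | C=C(C)[Mg]Br | starting material
4 | bromomagnesium 7,7-dimethoxy-2-methylhept-1-en-3-olate | C=C(C)C(O[Mg]Br)CCCC(OC)OC | intermediate
5 | 7,7-dimethoxy-2-methylhept-1-en-3-yl methyl carbonate (racemic) | C=C(C)C(OC(=O)OC)CCCC(OC)OC | intermediate
6 | methyl 2-methyl-7-oxohept-1-en-3-yl carbonate (racemic) | C=C(C)C(OC(=O)OC)CCCC=O | intermediate
7 | methyl 2-methyl-6-methylidene-7-oxohept-1-en-3-yl carbonate (racemic) | C=C(C)C(OC(=O)OC)CCC(=C)C=O | intermediate
8 | methyl 1-[(2R)-2-formyloxiran-2-yl]-4-methylpent-4-en-3-yl carbonate (carbonate carbon unassigned) | C=C(C)C(OC(=O)OC)CC[C@@]1(CO1)C=O | intermediate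
9 | furan-3-ylmethanol | OCc1ccoc1 | starting material
10 | lithium (2-lithiofuran-3-yl)methanolate | [Li]OCc1ccoc1[Li] | intermediate
11 | dilithium salt of trimethoxy[3-(oxidomethyl)furan-2-yl]borate | [Li]OCc1ccoc1[B-](OC)(OC)OC.[Li+] | intermediate
12 | 3-(hydroxymethyl)furan-2(5H)-one | O=C1OCC=C1CO | intermediate
13 | tert-butyl{[2-(tert-butyldimethylsilyloxy)furan-3-yl]methoxy}dimethylsilane | CC(C)(C)[Si](C)(C)OCc1ccoc1O[Si](C)(C)C(C)(C)C | intermediate
14 | (5S)-3-[(tert-butyldimethylsilyloxy)methyl]-5-[(R)-hydroxy{(2R)-2-[3-(methoxycarbonyloxy)-4-methylpent-4-en-1-yl]oxiran-2-yl}methyl]furan-2(5H)-one | C=C(C)C(OC(=O)OC)CC[C@@]1(CO1)[C@H](O)[C@H]1OC(=O)C(CO[Si](C)(C)C(C)(C)C)=C1 | intermediate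
15 | (5S)-3-[(tert-butyldimethylsilyloxy)methyl]-5-[(3R,4R,6R)-6-(prop-1-en-2-yl)-1,5-dioxaspiro[2.5]octan-4-yl]furan-2(5H)-one | C=C(C)[C@H]1CC[C@@]2(CO2)[C@H](O1)[C@H]1OC(=O)C(CO[Si](C)(C)C(C)(C)C)=C1 | intermediate
16 | (5S)-3-(hydroxymethyl)-5-[(3R,4R,6R)-6-(prop-1-en-2-yl)-1,5-dioxaspiro[2.5]octan-4-yl]furan-2(5H)-one | C=C(C)[C@H]1CC[C@@]2(CO2)[C@H](O1)[C@H]1OC(=O)C(CO)=C1 | intermediate
17 | (5S)-3-(bromomethyl)-5-[(3R,4R,6R)-6-(prop-1-en-2-yl)-1,5-dioxaspiro[2.5]octan-4-yl]furan-2(5H)-one | C=C(C)[C@H]1CC[C@@]2(CO2)[C@H](O1)[C@H]1OC(=O)C(CBr)=C1 | intermediate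
18 | acrolein | C=CC=O | starting material
19 | (4R,5S)-4-[(1S)-1-hydroxyprop-2-en-1-yl]-3-methylidene-5-[(3R,4R,6R)-6-(prop-1-en-2-yl)-1,5-dioxaspiro[2.5]octan-4-yl]dihydrofuran-2(3H)-one | C=C(C)[C@H]1CC[C@@]2(CO2)[C@H](O1)[C@H]1OC(=O)C(=C)[C@@H]1[C@@H](O)C=C | intermediate
20 | (1R,4R,5R,6S,7R,8S,9Z)-1,5:4,15-diepoxy-8-hydroxygermacra-9,11(13)-dien-12,6-olide | O[C@H]1/C=C(/C)[C@H]2CC[C@@]3(CO3)[C@H](O2)[C@H]2OC(=O)C(=C)[C@@H]21 | intermediate
21 | methacrylic acid | C=C(C)C(=O)O | starting material
22 | (1R,4R,5R,6S,7R,8R,9Z)-1,5:4,15-diepoxy-8-(methacryloyloxy)germacra-9,11(13)-dien-12,6-olide | C=C(C)C(=O)O[C@@H]1/C=C(/C)[C@H]2CC[C@@]3(CO3)[C@H](O2)[C@H]2OC(=O)C(=C)[C@@H]21 | intermediate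
23 | (1R,4R,5R,6S,7R,8R,9Z)-1,5:4,15-diepoxy-14-hydroxy-8-(methacryloyloxy)germacra-9,11(13)-dien-12,6-olide | C=C(C)C(=O)O[C@@H]1/C=C(/CO)[C@H]2CC[C@@]3(CO3)[C@H](O2)[C@H]2OC(=O)C(=C)[C@@H]21 | intermediate
24 | (1R,4R,5R,6S,7R,8R,9E)-1,5:4,15-diepoxy-8-(methacryloyloxy)-14-oxogermacra-9,11(13)-dien-12,6-olide | C=C(C)C(=O)O[C@@H]1/C=C(/C=O)[C@H]2CC[C@@]3(CO3)[C@H](O2)[C@H]2OC(=O)C(=C)[C@@H]21 | target

**Step count:** 15 steps in total. Longest linear sequence: 13 steps (steps 1–5 and 8–15, from cyclopentene); steps 6–7 make the furan partner.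

**Steps most likely to fail**

Step 8. The aldol stage may lose chelation control: non-chelated, dipole-minimised attack on the oxiranyl aldehyde gives the C5 epimer. The magnesium-bound oxirane may also be opened by bromide, the simple (5,6) selectivity may erode, and 14 may undergo retro-aldol before the ring closes. The fallback sets out from 8 and 13 and returns at 15. It moves stereocontrol from the substrate chelate to the reagent: the same two partners are joined under a halide-free chiral Lewis acid that binds α-oxygenated aldehydes in a bidentate way, a copper bis(oxazoline) or pybox triflate complex of divalent copper (a known catalyst class for enantioselective aldol additions of 2-silyloxyfurans), using the ligand antipode matched to the oxirane. The palladium closure follows unchanged. No new compound arises.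

Step 12. The C9 vinyl group may oligomerise by cross metathesis instead of closing onto the hindered isopropenyl group across the strained bicycle, and ruthenium hydrides may isomerise the free allylic alcohol to the ketone. The fallback sets out from 19 and returns at 22, replacing steps 12 and 13 by inverting before ring closure. Mitsunobu reaction of 19 with commercial 3-bromo-2-methylpropanoic acid (PPh3, DIAD) gives the 8R β-bromo ester F1, a masked methacrylate with no acrylate alkene to compete for the catalyst and with C8 in the configuration of the target. Ring-closing metathesis of F1 gives the macrocyclic β-bromo ester F2. Et3N then eliminates HBr from F2 to unveil the methacrylate 22.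

Step 13. The hindered ring carbinol may not undergo SN2 substitution: elimination to a diene, SN2' attack or acylation with retention can take over. The fallback sets out from 20 and returns at 22, and corrects C8 by redox instead of displacement. Dess–Martin oxidation of 20 gives the macrocyclic dienone F3. Corey–Bakshi–Shibata reduction with catecholborane, using the oxazaborolidine antipode that delivers the 8R carbinol, gives the 8β-alcohol F4. Acylation of F4 with methacrylic anhydride and DMAP gives 22 with retention.

Further compounds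
F0 | step 8 | none | none
F1 | step 12 | (4R,5S)-4-[(1R)-1-(3-bromo-2-methylpropanoyloxy)prop-2-en-1-yl]-3-methylidene-5-[(3R,4R,6R)-6-(prop-1-en-2-yl)-1,5-dioxaspiro[2.5]octan-4-yl]dihydrofuran-2(3H)-one | C=C(C)[C@H]1CC[C@@]2(CO2)[C@H](O1)[C@H]1OC(=O)C(=C)[C@@H]1[C@H](OC(=O)C(C)CBr)C=C
F2 | step 12 | (1R,4R,5R,6S,7R,8R,9Z)-8-(3-bromo-2-methylpropanoyloxy)-1,5:4,15-diepoxygermacra-9,11(13)-dien-12,6-olide | CC(CBr)C(=O)O[C@@H]1/C=C(/C)[C@H]2CC[C@@]3(CO3)[C@H](O2)[C@H]2OC(=O)C(=C)[C@@H]21
F3 | step 13 | (1R,4R,5R,6S,7S,9Z)-1,5:4,15-diepoxy-8-oxogermacra-9,11(13)-dien-12,6-olide | O=C1/C=C(/C)[C@H]2CC[C@@]3(CO3)[C@H](O2)[C@H]2OC(=O)C(=C)[C@@H]21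
F4 | step 13 | (1R,4R,5R,6S,7R,8R,9Z)-1,5:4,15-diepoxy-8-hydroxygermacra-9,11(13)-dien-12,6-olide | O[C@@H]1/C=C(/C)[C@H]2CC[C@@]3(CO3)[C@H](O2)[C@H]2OC(=O)C(=C)[C@@H]21
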